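The data stem from a simulated flask for substances that don't exist.

Two questions stand for two flasks, summer and dusk: which ends with more product, and how much each gives.

| setting | eta | beta | zeta | delta | summer | dusk |
|---|---|---|---|---|---|---|
| starting material | 0.80 M | 0.80 M | 0.80 M | 0.52 M | 0.80 M | 0.20 M |
| coupling partner | 0.64 M | 0.64 M | 0.64 M | 0.64 M | 0.640 M | 0.640 M |
| free catalyst | 1.1 mM | 1.9 mM | 3.6 mM | 3.1 mM | 3.1 mM | 1.0 mM |
| impurity | 1.8 mM | 1.8 mM | 1.8 mM | 1.8 mM | 1.8 mM | 1.8 mM |
| remark | run made earlier | run made earlier | run made earlier | run made earlier |  |  |
| time |  |  |  |  | 30 min | 30 min |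

- eta (time / min: product / %, starting material / %): 3.00: 12, 89; 6.00: 15, 86; 10.0: 18, 85; 12.0: 17, 83; 15.0: 18, 79
- beta (time / min: product / %, starting material / %): 1.33: 9, 91; 4.00: 21, 75; 8.00: 31, 69; 10.0: 37, 67; 15.0: 43, 59
- zeta (time / min: product / %, starting material / %): 1.33: 20, 79; 2.50: 33, 69; 4.00: 45, 58; 8.00: 76, 25; 15.0: 80, 20
- delta (time / min: product / %, starting material / %): 3.00: 43, 55; 6.00: 77, 22; 10.0: 97, 3; 12.0: 100, 0; 15.0: 101, 3

(readings scatter by 2 percentage points)

- which of the two ends with the higher amount of product, in percent of the starting material charged ("neither" if they lie within 2 percentage points) (summer / dusk / neither)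
- product at the end, in percent of the starting material charged, summer
- product at the end, in percent of the starting material charged, dusk

- what was read earlier has a scatter of 2 percentage points, one standard deviation
- steps thought possible: free catalyst + impurity -> spent catalyst; catalyst intermediate B <-> catalyst intermediate C; catalyst intermediate A -> by-product + catalyst intermediate B; coupling partner + free catalyst <-> catalyst intermediate A; catalyst intermediate D -> free catalyst + product; starting material + catalyst intermediate C -> catalyst intermediate D

I fold each recipe into one number. Impurity charged over catalyst charged gives, for the two flasks: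

summer: 0.581

dusk: 1.80

This ratio is my poison fraction, the share of the catalyst charge that the impurity can take if one impurity removes one catalyst. The even case, one, is the zero of my scale.

The runs read well on it. Zeta at 0.500 stops at 80 %, which is the partner charge as a fraction of the starting material, 80.0 %, and delta at 0.581 reaches 101 %. Beta at 0.947 is still climbing at 43 %, and eta at 1.64 stalls at 18 %.

So I put summer at the limit set by the coupling partner, its limiting reagent, 80.0 %. Dusk lies above one and should stall. But the fraction tells the side, not the distance, so I add eta's product per catalyst charged:

turnovers in eta: 131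

dusk: turnovers × catalyst charged / starting material charged = 65.5 %

This is rough: the two fractions differ, and eta's scatter is multiplied by 3.64 on the way to this figure.

The forecast holds that “The impurity kills catalyst about 1:1” and names summer as higher, with 80 % for summer and 60 % for dusk, lower than my dusk figure.

The flask gives summer: summer 80.0 %, dusk 65.2 %.

    free catalyst + impurity → spent catalyst (k = 50.0 L mol⁻¹ s⁻¹)
    catalyst intermediate B ⇌ catalyst intermediate C (K = 1.30, k = 1.30 s⁻¹)
    catalyst intermediate A → by-product + catalyst intermediate B (k = 8.80 s⁻¹)
    coupling partner + free catalyst ⇌ catalyst intermediate A (K = 1.80 L mol⁻¹, k = 130 L mol⁻¹ s⁻¹)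
    catalyst intermediate D → free catalyst + product (k = 2.10 s⁻¹)
    starting material + catalyst intermediate C → catalyst intermediate D (k = 45.0 L mol⁻¹ s⁻¹)

Dusk stops short because of the path from free catalyst and impurity to spent catalyst: the same run without it gives 100 %, not 65.2 %. Summer's poison fraction of 0.581 stands against spent catalyst at 58.1 % after 30.0 min, with 41.9 % still free. A neighbour of dusk charged with 0.0031 M of impurity has a fraction of 3.10, its spent catalyst stands at >99.9 %, and its product ends at 33.3 %.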